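**Plan**

Ring A is the 4-methoxy-5-methyl-2-isopropylphenoxy group, ring B the central arene and ring C the quinone. Rings B and C share one pattern (C1 aryloxy oxygen, C2 methyl, C3 oxygen, C4 H, C5 isopropyl, C6 oxygen), and the C6 oxygen of ring B is the C1 aryloxy oxygen of ring C. This is the pattern a 3-aryloxy-2-methyl-4-oxy-4-(3-methylbut-1-en-2-yl)cyclobutenone gives on ring expansion.
Retrosynthesis: after the O-methylation and the quinone oxidation are undone, C3–C4 of ring B and C3–C4 of ring C are cut together, which opens both rings to the ether-linked bis(4-alkenylcyclobutenone) 17. Next the two carbinol–alkenyl C–C bonds are cut, then the two O–C(sp2) bonds that tie each ether oxygen to a cyclobutenedione carbon.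
Forward: chlorodione 5 is made from diisopropyl squarate, ring A phenol 11 from carvacrol, and alkenyllithium 14 once, as a stock solution, from bromide 13. 11 is joined to 5, 14 is added, the alkoxide is capped with a second 5 and 14 is added again. One thermolysis then forms ring C and ring B, and Ag2O oxidation and O-methylation finish the route.
Stereochemistry: the target has no stereocentre. The two carbinol centres of 17 are made without control and vanish on aromatisation.

Key step: step 11

Remark: rotation about the diaryl ether bonds of the target is taken as free, and 2-bromo-3-methylbut-1-ene (13) is taken as a purchasable reagent.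

**Route**

Step 1
Reactants: 1 diisopropyl squarate
Product: 3 3-methyl-4-(propan-2-yloxy)cyclobut-3-ene-1,2-dione, via hydroxycyclobutenone 2 (not isolated)
Conditions: MeLi, THF, −78 °C; then 12 M HCl aq., CH2Cl2, rt
Reagents that add atoms: methyllithium, C[Li]; water, O
Why: 1,2-Addition of MeLi to one squarate carbonyl, then acid ionisation of the carbinol and hydrolytic loss of one isopropoxy group, is the standard squarate-to-alkylcyclobutenedione sequence.

Step 2
Reactants: 3 3-methyl-4-(propan-2-yloxy)cyclobut-3-ene-1,2-dione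
Product: 4 3-hydroxy-4-methylcyclobut-3-ene-1,2-dione
Conditions: 6 M HCl aq., THF, 50 °C
Reagents that add atoms: water, O
Why: Acid hydrolysis of the vinylogous isopropyl ester by addition–elimination of water should give the strongly acidic semisquaric acid.

Step 3
Reactants: 4 3-hydroxy-4-methylcyclobut-3-ene-1,2-dione
Product: 5 3-chloro-4-methylcyclobut-3-ene-1,2-dione
Conditions: (COCl)2, DMF (cat.), CH2Cl2, 0 °C to rt
Reagents that add atoms: oxalyl chloride, O=C(Cl)C(=O)Cl
Why: The vinylogous carboxylic acid is converted into the vinylogous acid chloride by the chloroiminium (Vilsmeier-type) species formed from oxalyl chloride and DMF.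

Step 4
Reactants: 6 carvacrol
Product: 7 2-methoxy-1-methyl-4-(propan-2-yl)benzene
Conditions: MeI, K2CO3, acetone, reflux
Reagents that add atoms: iodomethane, CI
Why: Williamson O-methylation of the phenol.

Step 5
Reactants: 7 2-methoxy-1-methyl-4-(propan-2-yl)benzene
Product: 8 1-bromo-4-methoxy-5-methyl-2-(propan-2-yl)benzene
Conditions: NBS, MeCN, 0 °C to rt
Reagents that add atoms: N-bromosuccinimide, O=C1CCC(=O)N1Br
Why: Electrophilic aromatic bromination should go para to the methoxy group, the most activated free position, as is usual for anisoles with NBS in MeCN.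

Step 6
Reactants: 8 1-bromo-4-methoxy-5-methyl-2-(propan-2-yl)benzene
Product: 11 4-methoxy-5-methyl-2-(propan-2-yl)phenol, via aryllithium 9 (not isolated), via dimethyl arylboronate 10 (not isolated)
Conditions: n-BuLi, THF, −78 °C; B(OMe)3, −78 °C to rt; then H2O2, NaOH aq., 0 °C to rt
Reagents that add atoms: trimethyl borate, COB(OC)OC; hydrogen peroxide, OO
Why: Bromine–lithium exchange and borylation (the borate atoms remain only in 10) are followed by alkaline peroxide oxidation, in which the aryl group migrates from boron to oxygen (borylation–oxidation of an aryl halide to a phenol).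

Step 7
Reactants: 11 4-methoxy-5-methyl-2-(propan-2-yl)phenol; 5 3-chloro-4-methylcyclobut-3-ene-1,2-dione
Product: 12 3-[4-methoxy-5-methyl-2-(propan-2-yl)phenoxy]-4-methylcyclobut-3-ene-1,2-dione
Conditions: Et3N, CH2Cl2, −20 °C to rt
Reagents that add atoms: none
Why: The phenoxide attacks the chlorine-bearing carbon of the vinylogous acid chloride and expels chloride (addition–elimination), so the hindered ring A–O–C1(ring B) bond is made as an acyl-type substitution and not as a diaryl ether coupling.

Step 8
Reactants: 13 2-bromo-3-methylbut-1-ene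
Product: 14 2-lithio-3-methylbut-1-ene
Conditions: t-BuLi (2 equiv), Et2O–pentane, −78 °C; titrated, kept under Ar at −20 °C or below
Reagents that add atoms: tert-butyllithium, [Li]C(C)(C)C
Why: Bromine–lithium exchange on the alkenyl bromide, with the second equivalent of t-BuLi destroying the tert-butyl bromide by elimination; the solution is made once on the scale needed for steps 9 and 10 and is re-titrated before each use.

Step 9
Reactants: 12 3-[4-methoxy-5-methyl-2-(propan-2-yl)phenoxy]-4-methylcyclobut-3-ene-1,2-dione; 14 2-lithio-3-methylbut-1-ene; 5 3-chloro-4-methylcyclobut-3-ene-1,2-dione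
Product: 16 4-[(2-methyl-3,4-dioxocyclobut-1-en-1-yl)oxy]-3-[4-methoxy-5-methyl-2-(propan-2-yl)phenoxy]-2-methyl-4-(3-methylbut-1-en-2-yl)cyclobut-2-en-1-one (racemic), via lithium alkoxide 15 (not isolated)
Conditions: 14 (1.05 equiv) added to 12, THF–Et2O, −78 °C; then 5, −78 to 0 °C
Reagents that add atoms: none
Why: The alkenyllithium should add 1,2 to the carbonyl next to the aryloxy-bearing carbon, the other carbonyl being deactivated as a vinylogous ester, and the tertiary lithium alkoxide should then displace chloride from 5 by addition–elimination; the new carbinol centre is formed without control, so 16 is racemic.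

Step 10
Reactants: 16 the ether-linked cyclobutenone–cyclobutenedione; 14 2-lithio-3-methylbut-1-ene
Product: 17 4-{[4-hydroxy-2-methyl-4-(3-methylbut-1-en-2-yl)-3-oxocyclobut-1-en-1-yl]oxy}-3-[4-methoxy-5-methyl-2-(propan-2-yl)phenoxy]-2-methyl-4-(3-methylbut-1-en-2-yl)cyclobut-2-en-1-one (mixture of two racemic diastereomers)
Conditions: 14 (1.0 equiv) added to 16, THF–Et2O, −95 °C; then AcOH, −78 °C
Reagents that add atoms: none
Why: Of the three carbonyl groups of 16 only the one next to the oxygen-bearing carbon of the cyclobutenedione is ketone-like (the other two are vinylogous ester carbonyls), so one equivalent of the alkenyllithium at low temperature should add there by 1,2-addition; the second carbinol centre is not controlled, which is harmless because both centres disappear in step 11.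

Step 11
Reactants: 17 the ether-linked bis(4-alkenylcyclobutenone)
Product: 19 2-{4-hydroxy-2-[4-methoxy-5-methyl-2-(propan-2-yl)phenoxy]-3-methyl-6-(propan-2-yl)phenoxy}-3-methyl-6-(propan-2-yl)benzene-1,4-diol, via ring C hydroquinone 18 (not isolated)
Conditions: degassed toluene (0.01 M), 110 °C, Ar
Reagents that add atoms: none
Why: Proposed new method: each 4-oxy-4-alkenylcyclobutenone should open by thermal conrotatory 4π ring opening with its C4 oxygen turning outward, which puts the 3-methylbut-1-en-2-yl group cis to the ketene, and the dienylketene should close by disrotatory 6π electrocyclisation (ketene carbon to terminal CH2) to a cyclohexa-2,4-dienone that tautomerises to the arene; the closest known reaction is the Moore ring expansion of a single 4-alkenyl-4-hydroxy- or 4-alkoxycyclobutenone to a hydroquinone, which has not been run twice across an ether link in which the C4 oxygen of one ring is the C3 substituent of the other. Ring C should close first, because its cyclobutenone carries the free hydroxyl, the strongest outward-rotating donor; this 6π closure makes C3–C4 of ring C and gives 18, in which the oxygen on C4 of the remaining cyclobutenone has become an ordinary aryl ether oxygen. The second 6π closure then makes C3–C4 of ring B and delivers the C3 phenol. No stereocentre is created and the two carbinol centres are erased, so the diastereomer mixture of 17 converges on one product. The step needs outward rotation of oxygen in both openings, secured by the donor oxygen on each sp3 carbon (a free hydroxyl for ring C, and for ring B an ether oxygen whose wrongly opened ketene can only reclose), and it needs 6π closure to outrun ketene capture by hydroxyl, secured by high dilution and by the eight-membered ring that any intramolecular lactonisation would require. The regiochemistry is already fixed in 17, since in each ring the ketene carbon becomes C3–OH and the carbinol carbon becomes C6–O.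

Step 12
Reactants: 19 the triaryl diether with ring C as hydroquinone
Product: 20 2-{4-hydroxy-2-[4-methoxy-5-methyl-2-(propan-2-yl)phenoxy]-3-methyl-6-(propan-2-yl)phenoxy}-3-methyl-6-(propan-2-yl)cyclohexa-2,5-diene-1,4-dione
Conditions: Ag2O, Na2SO4, Et2O, rt
Reagents that add atoms: none
Why: Ag2O oxidises the para-hydroquinone of ring C to the quinone much faster than it touches the single phenol of ring B (hydroquinone-to-quinone oxidation).

Step 13
Reactants: 20 the quinone with the free C3 phenol on ring B
Product: 21 2-{4-methoxy-2-[4-methoxy-5-methyl-2-(propan-2-yl)phenoxy]-3-methyl-6-(propan-2-yl)phenoxy}-3-methyl-6-(propan-2-yl)cyclohexa-2,5-diene-1,4-dione (CNP0335608.0)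
Conditions: MeI, Ag2O, MeCN, rt, dark
Reagents that add atoms: iodomethane, CI
Why: Purdie O-methylation with MeI and Ag2O alkylates the phenol under near-neutral conditions that the aryloxyquinone should tolerate.

**Compound list**

1 | diisopropyl squarate (3,4-di(propan-2-yloxy)cyclobut-3-ene-1,2-dione) | CC(C)OC1=C(OC(C)C)C(=O)C1=O | starting material
2 | 4-hydroxy-4-methyl-2,3-di(propan-2-yloxy)cyclobut-2-en-1-one (racemic) | CC(C)OC1=C(OC(C)C)C(C)(O)C1=O | intermediate (not isolated)
3 | 3-methyl-4-(propan-2-yloxy)cyclobut-3-ene-1,2-dione | CC(C)OC1=C(C)C(=O)C1=O | intermediate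
4 | 3-hydroxy-4-methylcyclobut-3-ene-1,2-dione | CC1=C(O)C(=O)C1=O | intermediate
5 | 3-chloro-4-methylcyclobut-3-ene-1,2-dione | CC1=C(Cl)C(=O)C1=O | intermediate
6 | carvacrol (2-methyl-5-(propan-2-yl)phenol) | Cc1ccc(C(C)C)cc1O | starting material
7 | 2-methoxy-1-methyl-4-(propan-2-yl)benzene | COc1cc(C(C)C)ccc1C | intermediate
8 | 1-bromo-4-methoxy-5-methyl-2-(propan-2-yl)benzene | COc1cc(C(C)C)c(Br)cc1C | intermediate
9 | [4-methoxy-5-methyl-2-(propan-2-yl)phenyl]lithium | [Li]c1cc(C)c(OC)cc1C(C)C | intermediate (not isolated)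
10 | dimethyl [4-methoxy-5-methyl-2-(propan-2-yl)phenyl]boronate | COB(OC)c1cc(C)c(OC)cc1C(C)C | intermediate (not isolated)
11 | 4-methoxy-5-methyl-2-(propan-2-yl)phenol | COc1cc(C(C)C)c(O)cc1C | intermediate
12 | 3-[4-methoxy-5-methyl-2-(propan-2-yl)phenoxy]-4-methylcyclobut-3-ene-1,2-dione | COc1cc(C(C)C)c(OC2=C(C)C(=O)C2=O)cc1C | intermediate
13 | 2-bromo-3-methylbut-1-ene | C=C(Br)C(C)C | starting material
14 | 2-lithio-3-methylbut-1-ene (stock solution in Et2O–pentane) | [Li]C(=C)C(C)C | intermediate
15 | lithium 2-[4-methoxy-5-methyl-2-(propan-2-yl)phenoxy]-3-methyl-1-(3-methylbut-1-en-2-yl)-4-oxocyclobut-2-en-1-olate (racemic) | COc1cc(C(C)C)c(OC2=C(C)C(=O)C2([O-])C(=C)C(C)C)cc1C.[Li+] | intermediate (not isolated)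
16 | 4-[(2-methyl-3,4-dioxocyclobut-1-en-1-yl)oxy]-3-[4-methoxy-5-methyl-2-(propan-2-yl)phenoxy]-2-methyl-4-(3-methylbut-1-en-2-yl)cyclobut-2-en-1-one (racemic) | COc1cc(C(C)C)c(OC2=C(C)C(=O)C2(OC3=C(C)C(=O)C3=O)C(=C)C(C)C)cc1C | intermediate
17 | 4-{[4-hydroxy-2-methyl-4-(3-methylbut-1-en-2-yl)-3-oxocyclobut-1-en-1-yl]oxy}-3-[4-methoxy-5-methyl-2-(propan-2-yl)phenoxy]-2-methyl-4-(3-methylbut-1-en-2-yl)cyclobut-2-en-1-one (two racemic diastereomers) | COc1cc(C(C)C)c(OC2=C(C)C(=O)C2(OC3=C(C)C(=O)C3(O)C(=C)C(C)C)C(=C)C(C)C)cc1C | intermediate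
18 | 4-[2,5-dihydroxy-6-methyl-3-(propan-2-yl)phenoxy]-3-[4-methoxy-5-methyl-2-(propan-2-yl)phenoxy]-2-methyl-4-(3-methylbut-1-en-2-yl)cyclobut-2-en-1-one (racemic) | COc1cc(C(C)C)c(OC2=C(C)C(=O)C2(Oc3c(C)c(O)cc(C(C)C)c3O)C(=C)C(C)C)cc1C | intermediate (not isolated)
19 | 2-{4-hydroxy-2-[4-methoxy-5-methyl-2-(propan-2-yl)phenoxy]-3-methyl-6-(propan-2-yl)phenoxy}-3-methyl-6-(propan-2-yl)benzene-1,4-diol | COc1cc(C(C)C)c(Oc2c(C)c(O)cc(C(C)C)c2Oc2c(C)c(O)cc(C(C)C)c2O)cc1C | intermediate
20 | 2-{4-hydroxy-2-[4-methoxy-5-methyl-2-(propan-2-yl)phenoxy]-3-methyl-6-(propan-2-yl)phenoxy}-3-methyl-6-(propan-2-yl)cyclohexa-2,5-diene-1,4-dione | COc1cc(C(C)C)c(Oc2c(C)c(O)cc(C(C)C)c2OC2=C(C)C(=O)C=C(C(C)C)C2=O)cc1C | intermediate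
21 | 2-{4-methoxy-2-[4-methoxy-5-methyl-2-(propan-2-yl)phenoxy]-3-methyl-6-(propan-2-yl)phenoxy}-3-methyl-6-(propan-2-yl)cyclohexa-2,5-diene-1,4-dione | COc1cc(C(C)C)c(Oc2c(C)c(OC)cc(C(C)C)c2OC2=C(C)C(=O)C=C(C(C)C)C2=O)cc1C | target

**Step count and risks**

Total step count: 13. Longest linear sequence: 9 steps (steps 1–3 or steps 4–6, then steps 7 and 9–13); step 8 is a one-step side branch that supplies reagent 14.

Steps most likely to fail:

1. Step 11. The twofold ring expansion may be diverted in three ways. The ring B cyclobutenone may open slowly or with the wrong sense of rotation while its C4 oxygen is still a vinylogous ester oxygen. A [3,3] shift may occur across the allyl vinyl ether array CH2=C–C4–O–C=C that links the two four-membered rings. A ketene of one half may be captured by a hydroxyl of the other half or by a second molecule. The fallback uses only single ring expansions of the ordinary 4-alkoxy and 4-hydroxy kind; it sets out from 12 and rejoins the route at 21. Alkoxide 15, made from 12 and 14 as in step 9, is capped with chloromethyl methyl ether instead of 5 to give the 4-(methoxymethoxy)cyclobutenone F1. Heating in toluene gives the C6-methoxymethyl-protected ring B phenol F2. MeI and K2CO3 give the C3 methyl ether F3, and HCl in MeOH frees the C6 phenol F4. F4 with 5 and Et3N gives the aryloxycyclobutenedione F5, addition of 14 gives the hydroxycyclobutenone F6, and heating gives the ring C hydroquinone F7. Ag2O oxidation of F7 then gives 21 directly.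

2. Step 9. The alkenyllithium may displace the aryloxy group by addition–elimination instead of adding to the carbonyl. The hindered tertiary alkoxide may also attack 5 too slowly, or act as a base on the vinylogously acidic methyl group of 5, so that 15 decomposes on warming. The fallback sets out from 12 (through 15) and rejoins at 16. Alkoxide 15 is captured at −78 °C with 3,4-dichlorocyclobut-3-ene-1,2-dione, which has no acidic methyl group and is the stronger electrophile, to give the chlorocyclobutenedione ether F8. The methyl group is then installed by Stille coupling with Me4Sn, with PdCl2(PPh3)2 and CuI as catalysts, which gives 16.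

3. Step 10. The alkenyllithium may add to the cyclobutenone carbonyl of the ring B unit, or attack the oxygen-bearing carbon of the dione and expel the tertiary alkoxide, instead of adding to the one ketone-like carbonyl. The fallback sets out from 16 and rejoins at 19. 16 is heated first, so that the competing cyclobutenone is consumed in a single ring expansion to the phenolic aryloxycyclobutenedione F9. Two equivalents of 14 are then used: the first only forms the lithium phenoxide and the second adds to the dione to give the hydroxycyclobutenone F10. A second heating gives 19.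

**Further compounds**

F1 | step 11 | 4-(methoxymethoxy)-3-[4-methoxy-5-methyl-2-(propan-2-yl)phenoxy]-2-methyl-4-(3-methylbut-1-en-2-yl)cyclobut-2-en-1-one (racemic) | COc1cc(C(C)C)c(OC2=C(C)C(=O)C2(OCOC)C(=C)C(C)C)cc1C
F2 | step 11 | 4-(methoxymethoxy)-3-[4-methoxy-5-methyl-2-(propan-2-yl)phenoxy]-2-methyl-5-(propan-2-yl)phenol | COc1cc(C(C)C)c(Oc2c(C)c(O)cc(C(C)C)c2OCOC)cc1C
F3 | step 11 | 1-methoxy-4-(methoxymethoxy)-3-[4-methoxy-5-methyl-2-(propan-2-yl)phenoxy]-2-methyl-5-(propan-2-yl)benzene | COc1cc(C(C)C)c(Oc2c(C)c(OC)cc(C(C)C)c2OCOC)cc1C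
F4 | step 11 | 4-methoxy-2-[4-methoxy-5-methyl-2-(propan-2-yl)phenoxy]-3-methyl-6-(propan-2-yl)phenol | COc1cc(C(C)C)c(Oc2c(C)c(OC)cc(C(C)C)c2O)cc1C
F5 | step 11 | 3-{4-methoxy-2-[4-methoxy-5-methyl-2-(propan-2-yl)phenoxy]-3-methyl-6-(propan-2-yl)phenoxy}-4-methylcyclobut-3-ene-1,2-dione | COc1cc(C(C)C)c(Oc2c(C)c(OC)cc(C(C)C)c2OC2=C(C)C(=O)C2=O)cc1C
F6 | step 11 | 4-hydroxy-3-{4-methoxy-2-[4-methoxy-5-methyl-2-(propan-2-yl)phenoxy]-3-methyl-6-(propan-2-yl)phenoxy}-2-methyl-4-(3-methylbut-1-en-2-yl)cyclobut-2-en-1-one (racemic) | COc1cc(C(C)C)c(Oc2c(C)c(OC)cc(C(C)C)c2OC2=C(C)C(=O)C2(O)C(=C)C(C)C)cc1C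
F7 | step 11 | 2-{4-methoxy-2-[4-methoxy-5-methyl-2-(propan-2-yl)phenoxy]-3-methyl-6-(propan-2-yl)phenoxy}-3-methyl-6-(propan-2-yl)benzene-1,4-diol | COc1cc(C(C)C)c(Oc2c(C)c(OC)cc(C(C)C)c2Oc2c(C)c(O)cc(C(C)C)c2O)cc1C
F8 | step 9 | 4-[(2-chloro-3,4-dioxocyclobut-1-en-1-yl)oxy]-3-[4-methoxy-5-methyl-2-(propan-2-yl)phenoxy]-2-methyl-4-(3-methylbut-1-en-2-yl)cyclobut-2-en-1-one (racemic) | COc1cc(C(C)C)c(OC2=C(C)C(=O)C2(OC3=C(Cl)C(=O)C3=O)C(=C)C(C)C)cc1C
F9 | step 10 | 3-{4-hydroxy-2-[4-methoxy-5-methyl-2-(propan-2-yl)phenoxy]-3-methyl-6-(propan-2-yl)phenoxy}-4-methylcyclobut-3-ene-1,2-dione | COc1cc(C(C)C)c(Oc2c(C)c(O)cc(C(C)C)c2OC2=C(C)C(=O)C2=O)cc1C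
F10 | step 10 | 4-hydroxy-3-{4-hydroxy-2-[4-methoxy-5-methyl-2-(propan-2-yl)phenoxy]-3-methyl-6-(propan-2-yl)phenoxy}-2-methyl-4-(3-methylbut-1-en-2-yl)cyclobut-2-en-1-one (racemic) | COc1cc(C(C)C)c(Oc2c(C)c(O)cc(C(C)C)c2OC2=C(C)C(=O)C2(O)C(=C)C(C)C)cc1C
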